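The numbers in the tables stem from a simulated flask with constants of no real substance, and the scatter is random.

By the last reading of the maple run the isomer of the product, 14% of the substrate charged, had drawn level with the target, 13%, though at its first reading it had stood at 0% beside 11%, so I wanted to know how that ratio would fall along the curve of the new flask.

| flask | substrate | coupling partner | catalyst | remark | time |
|---|---|---|---|---|---|
| cedar | 0.051 M | 0.027 M | 0.51 mM | run made earlier |  |
| larch | 0.051 M | 0.040 M | 0.51 mM | run made earlier |  |
| maple | 0.025 M | 0.0536 M | 0.51 mM | run made earlier |  |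
| flask | 0.051 M | 0.0536 M | 0.51 mM |  | 20 min |

| run | time / min | target / % | isomer of the product / % |
|---|---|---|---|
| cedar | 5.00 | 9 | 1 |
| cedar | 10.0 | 7 | 5 |
| cedar | 15.0 | 5 | 6 |
| cedar | 20.0 | 6 | 9 |
| larch | 1.50 | 7 | 0 |
| larch | 4.00 | 14 | 4 |
| larch | 8.00 | 15 | 4 |
| larch | 20.0 | 9 | 8 |
| maple | 1.50 | 11 | 0 |
| maple | 4.00 | 16 | 1 |
| maple | 8.00 | 18 | 5 |
| maple | 20.0 | 13 | 14 |

(each reading ± 1.5 percentage points)



1. ratio of target to isomer of the product at 20 s
2. ratio of target to isomer of the product at 2.5 min
3. ratio of target to isomer of the product at 20 min

The isomer lagged the target in the earlier runs, so I divided the final isomer readings of cedar, larch and maple by the area under their target curves, 6.50 min of charge fraction, which gave 0.0477 min⁻¹, the isomer clock, a pseudo-first-order rate constant for the isomer made per minute from each fraction of target standing. The flask had maple's partner charge, so I drew its target rising at first at 0.0733 min⁻¹ of the charge, and a straight rise puts isomer over target at the clock times half the elapsed time, which gave me a ratio of 126 at 20 s and 16.8 at 2.5 min. Maple's first isomer reading, with a scatter of 1.5 percentage points, could not exclude a small early source, however. I took the knee from maple, whose target reading topped at 18% near 8.00 min, and the crossing from its last reading, so my ratio at 20 min was 0.929.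

The forecast, holding that “The isomer appears with a lag, so it comes from the target”, gave 100, 13 and 0.9, lower than mine at the early times.

The flask gave 23.8, 10.0 and 1.04.

    target + catalyst ⇌ isomer of the product + catalyst, rate k1*[catalyst]*[target] forward; the back reaction follows from the equilibrium constant (k = 1.30 M⁻¹ s⁻¹)
    coupling partner → decomposed reagent (k = 5.60 × 10⁻⁴ s⁻¹)
    substrate + coupling partner ⇌ target (K = 8.30 M⁻¹, k = 0.0210 M⁻¹ s⁻¹)
    substrate + coupling partner ⇌ isomer of the product (K = 40.0 M⁻¹, k = 7.20 × 10⁻⁴ M⁻¹ s⁻¹)

With the direct passing of substrate and coupling partner into isomer taken away in both directions, the flask's ratio at 20 s stood at 148 rather than 23.8, so the clock needs a floor, the forward constants' quotient 0.0343 of isomer over target. Floor plus clock gave 10.6 for the flask at 2.5 min, against 10.0. The first step of the scheme runs in proportion to catalyst, so in the neighbour flask with 8.7 × 10⁻⁴ M of catalyst I scaled the clock to 0.0814 min⁻¹, which gave 7.35 at 2.5 min, and that neighbour showed 7.06.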